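**Retrosynthetic overview**
1. The γ-lactone (C9(=O)–O–C9′) is the only ring and is closed last. The C9′–OH of a monolignol-level arm attacks the C9 acyl carbon of a sinapic-acid-level arm, the acid + alcohol pairing presumed for lignan lactones.
2. C9′–OH comes from a two-hydride reduction of an activated C9′ acyl group. An N-acyloxazolidinone plays the role of the CoA thioester.
3. C8–C8′ comes from oxidative phenoxyl-radical coupling of unprotected methyl sinapate (at C8) with a chiral 3-(3,4,5-trimethoxyphenyl)propanoyl enolate (at C8′). The quinone methide loses H-8 and gives the E-arylidene directly.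
4. The oxazolidinone stands in for a dirigent protein and sets C8′ as R. No protecting groups or late O-methylation are needed, because the trimethoxy ring never has to be a phenol.
5. Building blocks: 3-(3,4,5-trimethoxyphenyl)propanoic acid, (S)-4-benzyloxazolidin-2-one, syringaldehyde and Ph3P=CHCO2Me.

Assumption: lignan numbering is used (C7–C9 = sinapoyl side chain, C7′–C9′ = trimethoxyphenylpropanoid side chain), and the given SMILES is read as the (3E,4R) isomer.

**Step 1**
Reactants: 1 3-(3,4,5-trimethoxyphenyl)propanoic acid; 2 (S)-4-benzyl-1,3-oxazolidin-2-one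
Product: 4 (S)-4-benzyl-3-[3-(3,4,5-trimethoxyphenyl)propanoyl]-1,3-oxazolidin-2-one, via mixed pivalic anhydride 3 (not isolated)
Conditions: PivCl, Et3N, THF, −20 °C, 1 h; then LiCl, 2, −20 °C → rt
Reagents that add atoms: pivaloyl chloride CC(C)(C)C(=O)Cl (its acyl group sits in 3 only)
Why: This is a mixed-anhydride N-acylation of an Evans oxazolidinone (LiCl/Et3N variant) in which the nitrogen attacks the unhindered acyl carbon of 3 rather than the pivaloyl carbon, and the auxiliary stereocentre is untouched.

**Step 2**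
Reactants: 5 syringaldehyde (4-hydroxy-3,5-dimethoxybenzaldehyde)
Product: 6 methyl (E)-sinapate (methyl (E)-3-(4-hydroxy-3,5-dimethoxyphenyl)prop-2-enoate)
Conditions: Ph3P=CHCO2Me (1.2 equiv), toluene, 90 °C
Reagents that add atoms: methyl (triphenylphosphoranylidene)acetate COC(=O)C=P(c1ccccc1)(c1ccccc1)c1ccccc1
Why: A Wittig olefination with a stabilised ylide tolerates the free phenol and gives the E-cinnamate.

**Step 3**
Reactants: 4 (S)-4-benzyl-3-[3-(3,4,5-trimethoxyphenyl)propanoyl]-1,3-oxazolidin-2-one (1.0 equiv); 6 methyl (E)-sinapate (1.3 equiv)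
Product: 10 methyl (E)-2-{(2R)-1-[(4S)-4-benzyl-2-oxo-1,3-oxazolidin-3-yl]-1-oxo-3-(3,4,5-trimethoxyphenyl)propan-2-yl}-3-(4-hydroxy-3,5-dimethoxyphenyl)prop-2-enoate, via lithium Z-enolate 7 (not isolated), via lithium sinapate phenoxide 8 (not isolated), via quinone methide adduct 9 (not isolated)
Conditions: LDA (2.4 equiv, commercial solution), THF, −78 °C, 30 min; Cu(II) 2-ethylhexanoate (2.3 equiv), −78 → −20 °C; aq NH4Cl/NH4OH; SiO2 chromatography removes homodimers, the minor C8′ epimer and any Z isomer
Reagents that add atoms: lithium diisopropylamide CC(C)[N-]C(C)C.[Li+] (its lithium sits in 7 and 8 only)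
Why: Proposed new method: Cu(II) takes one electron each from enolate 7 and phenoxide 8, the short-lived α-imidyl radical (held s-cis by Li/Cu chelation) is captured by the long-lived sinapate phenoxyl radical at C8, the carbon where sinapates dimerise in nature and where radicals add to cinnamates (the persistent-radical effect favours the cross product), bond formation on the face anti to the 4-benzyl group sets C8′ as R in the same sense as an Evans alkylation, and quinone methide 9 rearomatises by loss of the doubly activated H-8 to the conjugated E-alkene as open 8–8′ ferulate and sinapate dimers do; the closest known reaction types are Cu(II)/Fe(III) oxidative enolate heterocoupling, oxidative coupling of indole or pyrrole anions with chiral imide or sultam enolates, and oxidative homocoupling of 3-arylpropanoyl oxazolidinone enolates.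

**Step 4**
Reactants: 10 coupled imide ester (as named in step 3)
Product: 12 (3E,4R)-3-(4-hydroxy-3,5-dimethoxybenzylidene)-4-(3,4,5-trimethoxybenzyl)oxolan-2-one, via γ-hydroxy sinapate ester 11 (not isolated)
Conditions: LiBH4 (3 equiv), THF, 0 °C, 2 h; sat. aq NH4Cl, rt
Reagents that add atoms: none
Why: This is a reductive auxiliary cleavage followed by lactonisation, in which LiBH4 reduces the activated imide carbonyl to the C9′ carbinol while the push–pull (phenoxide-conjugated) α-branched methyl ester is inert at 0 °C, the C9′ alkoxide closes 5-exo-trig onto C9 with loss of methoxide, and no stereocentre or alkene geometry is touched.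

**Compound list**
1 | 3-(3,4,5-trimethoxyphenyl)propanoic acid | COc1cc(CCC(=O)O)cc(OC)c1OC | starting material
2 | (S)-4-benzyl-1,3-oxazolidin-2-one | O=C1N[C@@H](Cc2ccccc2)CO1 | starting material
3 | 3-(3,4,5-trimethoxyphenyl)propanoic pivalic anhydride | COc1cc(CCC(=O)OC(=O)C(C)(C)C)cc(OC)c1OC | intermediate (not isolated)
4 | (S)-4-benzyl-3-[3-(3,4,5-trimethoxyphenyl)propanoyl]-1,3-oxazolidin-2-one | COc1cc(CCC(=O)N2[C@@H](Cc3ccccc3)COC2=O)cc(OC)c1OC | intermediate
5 | syringaldehyde | COc1cc(C=O)cc(OC)c1O | starting material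
6 | methyl (E)-sinapate | COC(=O)/C=C/c1cc(OC)c(O)c(OC)c1 | intermediate
7 | lithium (Z)-enolate of 4 | COc1cc(C/C=C(\[O-])N2[C@@H](Cc3ccccc3)COC2=O)cc(OC)c1OC.[Li+] | intermediate (not isolated)
8 | lithium phenoxide of 6 | COC(=O)/C=C/c1cc(OC)c([O-])c(OC)c1.[Li+] | intermediate (not isolated)
9 | 8–8′ quinone methide adduct (C8′ R, C8 epimers, both converge) | COC(=O)C(C=C1C=C(OC)C(=O)C(OC)=C1)[C@@H](Cc1cc(OC)c(OC)c(OC)c1)C(=O)N1[C@@H](Cc2ccccc2)COC1=O | intermediate (not isolated)
10 | methyl (E)-2-{(2R)-1-[(4S)-4-benzyl-2-oxo-1,3-oxazolidin-3-yl]-1-oxo-3-(3,4,5-trimethoxyphenyl)propan-2-yl}-3-(4-hydroxy-3,5-dimethoxyphenyl)prop-2-enoate | COC(=O)/C(=C/c1cc(OC)c(O)c(OC)c1)[C@@H](Cc1cc(OC)c(OC)c(OC)c1)C(=O)N1[C@@H](Cc2ccccc2)COC1=O | intermediate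
11 | methyl (E)-2-[(2R)-1-hydroxy-3-(3,4,5-trimethoxyphenyl)propan-2-yl]-3-(4-hydroxy-3,5-dimethoxyphenyl)prop-2-enoate | COC(=O)/C(=C/c1cc(OC)c(O)c(OC)c1)[C@@H](Cc1cc(OC)c(OC)c(OC)c1)CO | intermediate (not isolated)
12 | (3E,4R)-3-(4-hydroxy-3,5-dimethoxybenzylidene)-4-(3,4,5-trimethoxybenzyl)oxolan-2-one | COc1cc(/C=C2/C(=O)OC[C@@H]2Cc2cc(OC)c(OC)c(OC)c2)cc(OC)c1O | target

**Total step count:** 4. **Longest linear sequence:** 3 (steps 1, 3, 4).

**Steps most likely to fail**

Step 3 is the highest risk. Possible failures are sinapate or imide homodimers, 8′–O–4 instead of 8′–8 bonding, and modest diastereoselectivity.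

The fallback sets out from 6 and 4 and returns at 9, and thereby 10. It separates C–C bond formation from quinone methide chemistry:
- Compound 6 is hydrogenated (H2, Pd/C, MeOH) to methyl dihydrosinapate F1.
- F1 is silylated (TBSCl, imidazole) to its TBS ether F2.
- F2 and 4 are deprotonated together with LDA, which gives the lithium ester enolate F3 beside 7.
- The two enolates are joined by the established Cu(II)/Fe(III) enolate–enolate heterocoupling to the dibenzylsuccinate-type imide ester F4 (C8′ R from the auxiliary, C8 epimers irrelevant).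
- TBAF/AcOH frees the phenol F5.
- One equivalent of DDQ (or Ag2O) in the presence of Et3N oxidises the 4-hydroxybenzyl group to quinone methide 9, which tautomerises to 10.

Step 4 is the second risk. Possible failures are endocyclic opening of the hindered imide and over-reduction of the newly formed lactone.

The fallback sets out from 10 and returns at 12. It reduces everything first and then closes the ring oxidatively:
- Excess DIBAL-H (CH2Cl2, −78 → 0 °C) gives the (2E,3R)-2-arylidene-3-benzylbutane-1,4-diol F6.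
- DDQ (2.1 equiv, 1,4-dioxane, rt) abstracts hydride only from C9, the carbinol that is vinylogous to the free phenol.
- The resulting hydroxy enal closes to the lactol F7, and a second hydride abstraction gives 12.
- This is a quinone-for-NAD+ version of the diol → lactol → lactone dehydrogenation, and it also recycles any over-reduced material from step 4.

Step 2 is the third risk. The acidic phenol can protonate the ylide and stall the olefination.

The fallback sets out from 5 and returns at 6. It replaces the ylide by condensation and decarboxylation: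
- Malonic acid in pyridine with catalytic piperidine at 80 °C gives syringylidenemalonic acid F8.
- F8 decarboxylates in the flask to (E)-sinapic acid F9.
- Fischer esterification (MeOH, cat. H2SO4, reflux) then gives 6.

**Further compounds**
F1 | step 3 | methyl 3-(4-hydroxy-3,5-dimethoxyphenyl)propanoate | COC(=O)CCc1cc(OC)c(O)c(OC)c1
F2 | step 3 | methyl 3-[4-(tert-butyldimethylsilyloxy)-3,5-dimethoxyphenyl]propanoate | COC(=O)CCc1cc(OC)c(O[Si](C)(C)C(C)(C)C)c(OC)c1
F3 | step 3 | lithium enolate of F2 (geometry immaterial) | COC([O-])=CCc1cc(OC)c(O[Si](C)(C)C(C)(C)C)c(OC)c1.[Li+]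
F4 | step 3 | methyl (3R)-4-[(4S)-4-benzyl-2-oxo-1,3-oxazolidin-3-yl]-2-[4-(tert-butyldimethylsilyloxy)-3,5-dimethoxybenzyl]-4-oxo-3-(3,4,5-trimethoxybenzyl)butanoate (C2 epimers) | COC(=O)C(Cc1cc(OC)c(O[Si](C)(C)C(C)(C)C)c(OC)c1)[C@@H](Cc1cc(OC)c(OC)c(OC)c1)C(=O)N1[C@@H](Cc2ccccc2)COC1=O
F5 | step 3 | methyl (3R)-4-[(4S)-4-benzyl-2-oxo-1,3-oxazolidin-3-yl]-2-(4-hydroxy-3,5-dimethoxybenzyl)-4-oxo-3-(3,4,5-trimethoxybenzyl)butanoate (C2 epimers) | COC(=O)C(Cc1cc(OC)c(O)c(OC)c1)[C@@H](Cc1cc(OC)c(OC)c(OC)c1)C(=O)N1[C@@H](Cc2ccccc2)COC1=O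
F6 | step 4 | (2E,3R)-2-(4-hydroxy-3,5-dimethoxybenzylidene)-3-(3,4,5-trimethoxybenzyl)butane-1,4-diol | OC/C(=C/c1cc(OC)c(O)c(OC)c1)[C@@H](Cc1cc(OC)c(OC)c(OC)c1)CO
F7 | step 4 | (3E,4R)-3-(4-hydroxy-3,5-dimethoxybenzylidene)-4-(3,4,5-trimethoxybenzyl)oxolan-2-ol (anomers) | COc1cc(/C=C2/C(O)OC[C@@H]2Cc2cc(OC)c(OC)c(OC)c2)cc(OC)c1O
F8 | step 2 | 2-(4-hydroxy-3,5-dimethoxybenzylidene)malonic acid | OC(=O)C(=Cc1cc(OC)c(O)c(OC)c1)C(=O)O
F9 | step 2 | (E)-sinapic acid | OC(=O)/C=C/c1cc(OC)c(O)c(OC)c1
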